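**Remarks and assumptions**

- The target has no stereocentre and no configurationally stable axis, so it is one achiral compound and no step has to control configuration.
- 4‑Fluoro‑3,5‑dimethylphenol (1) and 3,4,5‑trimethoxyphenol (7) are taken to be purchasable catalogue compounds.
- Ring convention: A is the 2,4,6‑trioxygenated end ring, F the 3,4,5‑trioxygenated end ring. In rings A–E, C1 is the flanked carbon whose oxygen leads toward ring F, C2/C6 are its ortho carbons, and C4 carries the oxygen leading toward ring A (or the end group).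

## The problem

The target is a linear hexamer of oxygenated benzene rings held together only by five diaryl ether oxygens, with fourteen free phenolic hydroxyls and no carbon substituent. There is no stereocentre, so the whole difficulty is constitutional: exactly six rings, one pyrogallol-type end (F), one phloroglucinol-type end (A). Every ether runs from an unhindered carbon (C4 of rings B–E, C1 of ring F) to C1 of the next ring toward A. That C1 is electron-rich and flanked by oxygen at C2 and C6, so neither nucleophilic aromatic substitution nor a copper-mediated coupling forms the bond well at the natural oxidation level. The free polyphenol is oxidised easily by air, base and most oxidants, so it should appear only in the last step. The enabling feature is that on rings A–E both C2 and C6 carry OH. If they carry formyl groups instead, C1 becomes an SNAr electrophile, and each formyl group can later be exchanged for OH by a Dakin-type oxidation. Ring F lacks this pattern but never has to act as an electrophile.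

## Retrosynthesis

**Target 20 to deca-phenol 19.** Four O–CH3 bonds are cut (three on ring F, one at C4 of ring A). Methyl is chosen because ring F then comes directly from commercial 7, the cap of ring A comes from iodomethane, and methyl ethers survive base, acid and peracid. The forward step is a global Lewis-acid demethylation, placed last so that the air-sensitive tetradecaphenol is handled once.

**Deca-phenol 19 to deca-aldehyde 17 (key disconnection).** The ten aryl C–O bonds at C2 and C6 of rings A–E are traced back to ten aryl C–CHO bonds, through the deca-formate 18. Making the flanked ether carbon directly has no good polar solution; replacing the two ortho hydroxyls by formyl groups inverts the polarity of C1 and makes all five ethers accessible by one reaction type. Precursor 17 is no smaller, but every one of its ether bonds is an SNAr bond. The forward reaction must give aryl rather than hydride migration at all ten aldehydes and must not over-oxidise the emerging phenols.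

**Deca-aldehyde 17 to phenol 15 and block 16, then repeatedly back to 7.** The C1–O bond of ring A is cut, then in turn those of rings B, C, D and E (15 from 14, 14 from 13 + 6, 13 from 12, 12 from 11 + 6, 11 from 10, 10 from 9 + 6, 9 from 8, 8 from 7 + 6). Growth starts at ring F, so the chain is always the nucleophile (an unhindered phenol) and the electrophile is always a monomer.

- Fluoride rather than chloride is the leaving group in 6 and 16. The formyl-flanked ether carbons already in the chain are themselves SNAr-active with an acidic phenoxide as leaving group. Only a leaving group that is displaced far faster than aryloxide keeps the incoming phenoxide from attacking inside the chain.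
- The chain-end phenol is masked as a methoxymethyl ether (6, 8, 10, 12, 14). It is installed with an amine base, is stable to carbonate, and is removed by aqueous acid. Basic or nucleophilic deprotections would attack the activated ethers, and hydrogenolysis would endanger the aldehydes.

**Blocks 6 and 16 to phenol 5, then to 3, 2 and 1.** Both blocks come from one phenol, 5, by O-alkylation. The two formyl groups of 5 are traced to the two methyl groups of 1, by C–H oxidation through the bis(dibromomethyl) compound 3. Ring formylation is not an option because it would place the formyl groups ortho to the hydroxyl, not ortho to fluorine. The acetate 2 deactivates the ring so that bromination goes to the benzylic positions; it is lost again on the way to 5 (through 4).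

## Roads not taken

**Alternative 1:** All five ether bonds are cut at once. Six molecules of 2,6‑dimethoxyphenol A1 would be coupled oxidatively (Cu/amine/O2 or laccase), each phenoxyl oxygen bonding to the para carbon of the next unit, to give hexamer A2.
- Merits: this is by far the shortest route on paper. The monomer is a commodity, the regiochemistry of O–to–para coupling is exactly the hindered-oxygen/unhindered-carbon linkage of the target, and no activating group has to be removed.
- Weak points: phenoxyl coupling gives a distribution of chain lengths that also redistributes, so A2 would be a minor component to be separated from its neighbours. Para C–C coupling competes strongly for this monomer. The tail ring of A2 has C–H where ring A of the target has its C4 oxygen, so a further site-selective oxidation would be needed.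
- Comparison: the chosen plan is much longer, but each ring is added in a separate, site-defined step, which gives exact control of length and constitution.

**Alternative 2:** Two C–C bonds of ring C are cut. The dienolate of the AB-bearing 3‑aryloxyglutaconate A3 would condense twice with the DEF-bearing aryloxymalonate A4 (double Claisen condensation, then aromatisation) to give hexamer A5 with ring C as a 4,6‑dihydroxyisophthalate.
- Merits: it is convergent, so its longest linear sequence is shorter than that of the chosen plan. The B–C and C–D ethers arise from simple O-alkylations, and the most crowded carbon of ring C is built by ring synthesis rather than substitution.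
- Weak points: A3 and A4 already contain the A–B, D–E and E–F hindered ethers, which need their own solution, so only two of the five ethers are addressed. The acidic C–H of A4 would quench the dienolate of A3 by proton transfer instead of acylating it, and its ester groups are hindered. Two ester groups on A5 must afterwards be hydrolysed and decarboxylated.
- Comparison: convergence is better here. The chosen plan offers instead one uniform bond-forming reaction for all five ethers, from a single building block.

**Alternative 3:** Both ether bonds at ring D are cut. The CpRu+ complex A6 of 2,5‑dichloro‑1,3‑dimethoxybenzene would react first with the hindered ABC phenol A7 at the open C–Cl and then with the EF phenol A8 at the flanked C–Cl, giving complex A9. Decomplexation and demethylation would then lead to 20.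
- Merits: π-complexation activates an electron-rich, doubly ortho-oxygenated chloroarene without auxiliary carbon substituents. All oxygens are at the correct oxidation level from the start, so no tenfold oxidation is needed, and the route is convergent. In redox economy this is better than the chosen plan.
- Weak points: A7 and A8 contain three of the five hindered ethers (A–B, B–C, E–F), each needing its own complexation/substitution/decomplexation cycle with stoichiometric ruthenium. The second substitution takes place at a flanked carbon of a ring that by then carries three donor oxygens. A7 is a hindered, easily oxidised 2,6‑dialkoxyphenoxide. Arene exchange among six electron-rich rings can move the metal off ring D.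
- Comparison: the chosen plan pays for its metal-free, single-block assembly with the burden of the tenfold oxidation in step 15.

Key step: step 15

## Route

Step 1
Reactants: 1 4‑fluoro‑3,5‑dimethylphenol
Product: 2 4‑fluoro‑3,5‑dimethylphenyl acetate
Conditions: Ac2O, pyridine, DMAP (cat.), CH2Cl2, rt
Reagents that add atoms: acetic anhydride, CC(=O)OC(C)=O
Why: Standard O‑acylation of a phenol; the ester lowers the electron density of the ring so that the following bromination goes to the benzylic positions and not into the ring.

Step 2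
Reactants: 2 4‑fluoro‑3,5‑dimethylphenyl acetate
Product: 3 3,5‑bis(dibromomethyl)‑4‑fluorophenyl acetate
Conditions: NBS (4.6 equiv), AIBN (cat.), PhCF3, reflux, visible light
Reagents that add atoms: N‑bromosuccinimide, O=C1CCC(=O)N1Br
Why: Exhaustive Wohl–Ziegler benzylic bromination; each methyl group should take two bromines because the α‑bromobenzyl radical is still stabilised, while a third bromine is disfavoured sterically next to the ortho fluorine.

Step 3
Reactants: 3 3,5‑bis(dibromomethyl)‑4‑fluorophenyl acetate
Product: 5 2‑fluoro‑5‑hydroxyisophthalaldehyde, via 4‑fluoro‑3,5‑diformylphenyl acetate 4 (not isolated)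
Conditions: AgNO3 (4.4 equiv), acetone/H2O, 50 °C, dark; filter; then 2 M H2SO4, 60 °C
Reagents that add atoms: water, O
Why: Silver-assisted hydrolysis of benzal bromides to aldehydes, followed by acid-catalysed hydrolysis of the aryl acetate; the medium is acidic throughout, so no phenoxide is present next to the activated C–F bond and self-condensation is avoided.

Step 4
Reactants: 5 2‑fluoro‑5‑hydroxyisophthalaldehyde
Product: 6 2‑fluoro‑5‑(methoxymethoxy)isophthalaldehyde
Conditions: MOMCl (1.5 equiv), i‑Pr2NEt (2 equiv), CH2Cl2, 0 °C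
Reagents that add atoms: chloromethyl methyl ether, COCCl
Why: O‑alkylation of an acidic phenol with a very reactive alkylating agent and a hindered amine base; alkylation should be far faster than any SNAr attack of the ammonium phenoxide on the product in CH2Cl2 at 0 °C.

Step 5
Reactants: 7 3,4,5‑trimethoxyphenol; 6 2‑fluoro‑5‑(methoxymethoxy)isophthalaldehyde
Product: 8 5‑(methoxymethoxy)‑2‑(3,4,5‑trimethoxyphenoxy)isophthalaldehyde (MOM-protected E–F dimer)
Conditions: K2CO3 (1.5 equiv), dry DMSO, rt to 40 °C, N2
Reagents that add atoms: none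
Why: SNAr (addition–elimination) of an electron-rich phenoxide at a fluoride activated by two ortho formyl groups; the acetal and the aldehydes are stable to carbonate.

Step 6
Reactants: 8 MOM-protected E–F dimer
Product: 9 5‑hydroxy‑2‑(3,4,5‑trimethoxyphenoxy)isophthalaldehyde (E–F phenol)
Conditions: 3 M aq. HCl/THF (1:3), 50 °C
Reagents that add atoms: none
Why: Acid hydrolysis of an aryl methoxymethyl ether; aldehydes, methyl ethers and the diaryl ether are inert to aqueous acid, and the formyl-flanked ether is not exposed to any nucleophile.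

Step 7
Reactants: 9 E–F phenol; 6 2‑fluoro‑5‑(methoxymethoxy)isophthalaldehyde
Product: 10 2‑[3,5‑diformyl‑4‑(3,4,5‑trimethoxyphenoxy)phenoxy]‑5‑(methoxymethoxy)isophthalaldehyde (MOM-protected D–E–F trimer)
Conditions: K2CO3 (1.5 equiv), 6 (1.2 equiv), dry DMSO, 40–60 °C, N2
Reagents that add atoms: none
Why: SNAr as in step 5; the phenoxide is now less nucleophilic (two meta formyl groups), but fluoride is displaced much faster than the aryloxide on ring E, which should keep the attack at the C–F carbon of 6.

Step 8
Reactants: 10 MOM-protected D–E–F trimer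
Product: 11 2‑[3,5‑diformyl‑4‑(3,4,5‑trimethoxyphenoxy)phenoxy]‑5‑hydroxyisophthalaldehyde (D–E–F phenol)
Conditions: 3 M aq. HCl/THF (1:3), 50 °C
Reagents that add atoms: none
Why: Acid hydrolysis of the aryl methoxymethyl ether as in step 6.

Step 9
Reactants: 11 D–E–F phenol; 6 2‑fluoro‑5‑(methoxymethoxy)isophthalaldehyde
Product: 12 2‑{3,5‑diformyl‑4‑[3,5‑diformyl‑4‑(3,4,5‑trimethoxyphenoxy)phenoxy]phenoxy}‑5‑(methoxymethoxy)isophthalaldehyde (MOM-protected C–D–E–F tetramer)
Conditions: K2CO3 (1.5 equiv), 6 (1.2 equiv), dry DMSO, 40–60 °C, N2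
Reagents that add atoms: none
Why: SNAr as in step 7, with the same nucleophile type and the same electrophile.

Step 10
Reactants: 12 MOM-protected C–D–E–F tetramer
Product: 13 2‑{3,5‑diformyl‑4‑[3,5‑diformyl‑4‑(3,4,5‑trimethoxyphenoxy)phenoxy]phenoxy}‑5‑hydroxyisophthalaldehyde (C–D–E–F phenol)
Conditions: 3 M aq. HCl/THF (1:3), 50 °C
Reagents that add atoms: none
Why: Acid hydrolysis of the aryl methoxymethyl ether as in step 6.

Step 11
Reactants: 13 C–D–E–F phenol; 6 2‑fluoro‑5‑(methoxymethoxy)isophthalaldehyde
Product: 14 2‑(3,5‑diformyl‑4‑{3,5‑diformyl‑4‑[3,5‑diformyl‑4‑(3,4,5‑trimethoxyphenoxy)phenoxy]phenoxy}phenoxy)‑5‑(methoxymethoxy)isophthalaldehyde (MOM-protected B–C–D–E–F pentamer)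
Conditions: K2CO3 (1.5 equiv), 6 (1.2 equiv), dry DMSO, 40–60 °C, N2
Reagents that add atoms: none
Why: SNAr as in step 7.

Step 12
Reactants: 14 MOM-protected B–C–D–E–F pentamer
Product: 15 2‑(3,5‑diformyl‑4‑{3,5‑diformyl‑4‑[3,5‑diformyl‑4‑(3,4,5‑trimethoxyphenoxy)phenoxy]phenoxy}phenoxy)‑5‑hydroxyisophthalaldehyde (B–C–D–E–F phenol)
Conditions: 3 M aq. HCl/THF (1:3), 50 °C
Reagents that add atoms: none
Why: Acid hydrolysis of the aryl methoxymethyl ether as in step 6.

Step 13
Reactants: 5 2‑fluoro‑5‑hydroxyisophthalaldehyde
Product: 16 2‑fluoro‑5‑methoxyisophthalaldehyde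
Conditions: MeI (8 equiv), K2CO3, acetone, rt
Reagents that add atoms: iodomethane, CI
Why: Williamson O‑methylation; the phenoxide of 5 is itself no electrophile (para O−), and with a large excess of iodomethane at room temperature methylation should outrun attack of the phenoxide on the product.

Step 14
Reactants: 15 B–C–D–E–F phenol; 16 2‑fluoro‑5‑methoxyisophthalaldehyde
Product: 17 2‑[3,5‑diformyl‑4‑(3,5‑diformyl‑4‑{3,5‑diformyl‑4‑[3,5‑diformyl‑4‑(3,4,5‑trimethoxyphenoxy)phenoxy]phenoxy}phenoxy)phenoxy]‑5‑methoxyisophthalaldehyde (deca-aldehyde hexamer)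
Conditions: K2CO3 (1.5 equiv), 16 (1.3 equiv), dry DMSO, 40–60 °C, N2
Reagents that add atoms: none
Why: SNAr as in step 7; it completes the chain with the methyl-capped ring A.

Step 15
Reactants: 17 deca-aldehyde hexamer
Product: 19 deca-phenol hexamer (OH at C2 and C6 of rings A–E; OMe at C4 of ring A; ring F 3,4,5‑trimethoxy), via deca-formate hexamer 18 (not isolated)
Conditions: mCPBA (30 equiv, dried), CH2Cl2, 0 to 40 °C; aq. Na2SO3 wash; then degassed MeOH, HCl (cat.), Ar, rt
Reagents that add atoms: 3‑chloroperoxybenzoic acid (mCPBA), OOC(=O)c1cccc(Cl)c1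
Why: The peracid adds to each formyl carbon to give a Criegee adduct, from which the ring carbon (C2 or C6 of rings A–E) shifts to oxygen with loss of 3‑chlorobenzoate, so every C–CHO becomes C–OCHO; this is the Baeyer–Villiger (Dakin-type) oxidation, whose closest known use is on 2‑alkoxy‑ and 2‑aryloxybenzaldehydes obtained by SNAr, including ones whose ortho oxygen is flanked on both sides and ones with a meta halogen or meta alkoxy group. No ring is closed and no stereocentre is formed. The selectivity needed is aryl over hydride migration at all ten sites; the ether oxygen on C1 is ortho to every migrating carbon and stabilises the electron-deficient transition state, while the other substituents (second formyl or formyloxy group, C4 oxygen) are meta and act only inductively. As long as oxidant is present the new oxygens remain electron-poor aryl formates (18), which keeps the peracid away from the emerging electron-rich rings, and ring F should not be hydroxylated by unbuffered mCPBA at this temperature. After reductive removal of excess peracid, acid methanolysis transfers the ten formyl groups to methanol without passing through air-sensitive phenoxides. Methyl ethers and diaryl ethers are inert throughout.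

Step 16
Reactants: 19 deca-phenol hexamer
Product: 20 2‑[3,5‑dihydroxy‑4‑(3,5‑dihydroxy‑4‑{3,5‑dihydroxy‑4‑[3,5‑dihydroxy‑4‑(3,4,5‑trihydroxyphenoxy)phenoxy]phenoxy}phenoxy)phenoxy]benzene‑1,3,5‑triol (target)
Conditions: BBr3 (30 equiv), CH2Cl2, −78 °C to rt, Ar; then degassed H2O
Reagents that add atoms: none
Why: Lewis-acid cleavage of aryl methyl ethers (boron coordination, then SN2 attack of bromide at methyl); diaryl ethers have no sp3 carbon to attack and stay intact, and the large excess allows for the ten free phenols that bind boron first.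

## Compound list

1 | 4‑fluoro‑3,5‑dimethylphenol | Cc1cc(O)cc(C)c1F | starting material
2 | 4‑fluoro‑3,5‑dimethylphenyl acetate | CC(=O)Oc1cc(C)c(F)c(C)c1 | intermediate
3 | 3,5‑bis(dibromomethyl)‑4‑fluorophenyl acetate | CC(=O)Oc1cc(C(Br)Br)c(F)c(C(Br)Br)c1 | intermediate
4 | 4‑fluoro‑3,5‑diformylphenyl acetate | CC(=O)Oc1cc(C=O)c(F)c(C=O)c1 | intermediate (not isolated)
5 | 2‑fluoro‑5‑hydroxyisophthalaldehyde | O=Cc1cc(O)cc(C=O)c1F | intermediate
6 | 2‑fluoro‑5‑(methoxymethoxy)isophthalaldehyde | COCOc1cc(C=O)c(F)c(C=O)c1 | intermediate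
7 | 3,4,5‑trimethoxyphenol | COc1cc(O)cc(OC)c1OC | starting material
8 | 5‑(methoxymethoxy)‑2‑(3,4,5‑trimethoxyphenoxy)isophthalaldehyde | COCOc1cc(C=O)c(Oc2cc(OC)c(OC)c(OC)c2)c(C=O)c1 | intermediate
9 | 5‑hydroxy‑2‑(3,4,5‑trimethoxyphenoxy)isophthalaldehyde | Oc1cc(C=O)c(Oc2cc(OC)c(OC)c(OC)c2)c(C=O)c1 | intermediate
10 | MOM-protected D–E–F trimer (tetra-aldehyde) | COCOc1cc(C=O)c(Oc2cc(C=O)c(Oc3cc(OC)c(OC)c(OC)c3)c(C=O)c2)c(C=O)c1 | intermediate
11 | D–E–F phenol (tetra-aldehyde) | Oc1cc(C=O)c(Oc2cc(C=O)c(Oc3cc(OC)c(OC)c(OC)c3)c(C=O)c2)c(C=O)c1 | intermediate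
12 | MOM-protected C–D–E–F tetramer (hexa-aldehyde) | COCOc1cc(C=O)c(Oc2cc(C=O)c(Oc3cc(C=O)c(Oc4cc(OC)c(OC)c(OC)c4)c(C=O)c3)c(C=O)c2)c(C=O)c1 | intermediate
13 | C–D–E–F phenol (hexa-aldehyde) | Oc1cc(C=O)c(Oc2cc(C=O)c(Oc3cc(C=O)c(Oc4cc(OC)c(OC)c(OC)c4)c(C=O)c3)c(C=O)c2)c(C=O)c1 | intermediate
14 | MOM-protected B–C–D–E–F pentamer (octa-aldehyde) | COCOc1cc(C=O)c(Oc2cc(C=O)c(Oc3cc(C=O)c(Oc4cc(C=O)c(Oc5cc(OC)c(OC)c(OC)c5)c(C=O)c4)c(C=O)c3)c(C=O)c2)c(C=O)c1 | intermediate
15 | B–C–D–E–F phenol (octa-aldehyde) | Oc1cc(C=O)c(Oc2cc(C=O)c(Oc3cc(C=O)c(Oc4cc(C=O)c(Oc5cc(OC)c(OC)c(OC)c5)c(C=O)c4)c(C=O)c3)c(C=O)c2)c(C=O)c1 | intermediate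
16 | 2‑fluoro‑5‑methoxyisophthalaldehyde | COc1cc(C=O)c(F)c(C=O)c1 | intermediate
17 | deca-aldehyde hexamer | COc1cc(C=O)c(Oc2cc(C=O)c(Oc3cc(C=O)c(Oc4cc(C=O)c(Oc5cc(C=O)c(Oc6cc(OC)c(OC)c(OC)c6)c(C=O)c5)c(C=O)c4)c(C=O)c3)c(C=O)c2)c(C=O)c1 | intermediate
18 | deca-formate hexamer | COc1cc(OC=O)c(Oc2cc(OC=O)c(Oc3cc(OC=O)c(Oc4cc(OC=O)c(Oc5cc(OC=O)c(Oc6cc(OC)c(OC)c(OC)c6)c(OC=O)c5)c(OC=O)c4)c(OC=O)c3)c(OC=O)c2)c(OC=O)c1 | intermediate (not isolated)
19 | deca-phenol hexamer with four methyl ethers | COc1cc(O)c(Oc2cc(O)c(Oc3cc(O)c(Oc4cc(O)c(Oc5cc(O)c(Oc6cc(OC)c(OC)c(OC)c6)c(O)c5)c(O)c4)c(O)c3)c(O)c2)c(O)c1 | intermediate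
20 | 2‑[3,5‑dihydroxy‑4‑(3,5‑dihydroxy‑4‑{3,5‑dihydroxy‑4‑[3,5‑dihydroxy‑4‑(3,4,5‑trihydroxyphenoxy)phenoxy]phenoxy}phenoxy)phenoxy]benzene‑1,3,5‑triol | Oc1cc(O)c(Oc2cc(O)c(Oc3cc(O)c(Oc4cc(O)c(Oc5cc(O)c(Oc6cc(O)c(O)c(O)c6)c(O)c5)c(O)c4)c(O)c3)c(O)c2)c(O)c1 | target

## Step count and risks

Total step count: 16. Longest linear sequence: 15 steps (steps 1–12, 14, 15, 16, from 1 to 20); step 13 is a one-step branch from 5.

**Step 15 (key step).** Hydride migration instead of aryl migration at one or more of the ten aldehydes would give carboxylic acids. Each migrating carbon has only one ortho donor, which is twisted by its two neighbours, and it carries a meta formyl or formyloxy group. Any loss of selectivity per site is multiplied tenfold. Slow conversion of the last aldehydes and attack of peracid on ring F are secondary risks.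

Fallback, from 17 back to 19: the competing hydride is removed from the substrate. Addition of MeMgBr (THF, −78 °C) to all ten aldehydes should give the deca(1‑hydroxyethyl) hexamer F1, as a mixture of stereoisomers whose stereocentres are erased at once. Dess–Martin oxidation should give the deca-acetyl hexamer F2. Baeyer–Villiger oxidation of these aryl methyl ketones (mCPBA, cat. TFA, CH2Cl2), in which aryl migrates in preference to methyl, should give the deca-acetate hexamer F3. Acid methanolysis (HCl, degassed MeOH) returns to 19.

**Step 14 (and, to a smaller degree, steps 7, 9 and 11).** The phenoxide may attack a formyl-flanked ether carbon inside the chain instead of the C–F carbon, which would exchange chain segments and scramble the chain length. The chance grows with the number of activated ethers in the nucleophile, and the electron-poor phenoxide reacts slowly.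

Fallback, from 15 back to 17: the eight aldehydes of 15 are masked (HC(OMe)3, MeOH, cat. TsOH) as the octakis(dimethyl acetal) phenol F4. Its phenoxide is more nucleophilic and its internal ethers are no longer activated. Coupling with 16 (K2CO3, DMSO) should give the hexamer F5, with ring A as dialdehyde and rings B–E as bis(dimethyl acetals). Aqueous HCl/THF then frees the eight aldehydes to give 17.

**Step 2.** Bromination may stop unevenly, giving mixtures of CH2Br, CHBr2 and CBr3 groups, or go into the ring, because four C–H bonds at two sites must react to exactly the same degree.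

Fallback, from 2 back to 5: NBS (2.1 equiv) should give 3,5‑bis(bromomethyl)‑4‑fluorophenyl acetate F6. KOAc in DMF should give the triacetate (5‑acetoxy‑2‑fluoro‑1,3‑phenylene)bis(methylene) diacetate F7. K2CO3 in MeOH should give 4‑fluoro‑3,5‑bis(hydroxymethyl)phenol F8 (no formyl group is present yet, so the C–F bond is not activated toward methoxide). Activated MnO2 (EtOAc, rt) oxidises the two benzylic alcohols to give 5.

**Step 16.** Oxidative degradation of the free tetradecaphenol during work-up and chromatography, and incomplete cleavage that leaves partly methylated material of nearly the same polarity, are the likely problems.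

Fallback, from 19 back to 20: the crude product of the BBr3 reaction is not purified but acetylated (Ac2O, pyridine) to the tetradeca-acetate F9. F9 is stable to air and separable from under-demethylated material on silica. Acid methanolysis (HCl from AcCl, degassed MeOH, Ar) then gives 20, with only volatile by-products.

## Further compounds

F1 | step 15 | deca(1‑hydroxyethyl) hexamer (mixture of stereoisomers, configuration not controlled) | COc1cc(C(C)O)c(Oc2cc(C(C)O)c(Oc3cc(C(C)O)c(Oc4cc(C(C)O)c(Oc5cc(C(C)O)c(Oc6cc(OC)c(OC)c(OC)c6)c(C(C)O)c5)c(C(C)O)c4)c(C(C)O)c3)c(C(C)O)c2)c(C(C)O)c1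
F2 | step 15 | deca-acetyl hexamer | COc1cc(C(C)=O)c(Oc2cc(C(C)=O)c(Oc3cc(C(C)=O)c(Oc4cc(C(C)=O)c(Oc5cc(C(C)=O)c(Oc6cc(OC)c(OC)c(OC)c6)c(C(C)=O)c5)c(C(C)=O)c4)c(C(C)=O)c3)c(C(C)=O)c2)c(C(C)=O)c1
F3 | step 15 | deca-acetate hexamer | COc1cc(OC(C)=O)c(Oc2cc(OC(C)=O)c(Oc3cc(OC(C)=O)c(Oc4cc(OC(C)=O)c(Oc5cc(OC(C)=O)c(Oc6cc(OC)c(OC)c(OC)c6)c(OC(C)=O)c5)c(OC(C)=O)c4)c(OC(C)=O)c3)c(OC(C)=O)c2)c(OC(C)=O)c1
F4 | step 14 | octakis(dimethyl acetal) of the B–C–D–E–F phenol | Oc1cc(C(OC)OC)c(Oc2cc(C(OC)OC)c(Oc3cc(C(OC)OC)c(Oc4cc(C(OC)OC)c(Oc5cc(OC)c(OC)c(OC)c5)c(C(OC)OC)c4)c(C(OC)OC)c3)c(C(OC)OC)c2)c(C(OC)OC)c1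
F5 | step 14 | hexamer with ring A as dialdehyde and rings B–E as bis(dimethyl acetals) | COc1cc(C=O)c(Oc2cc(C(OC)OC)c(Oc3cc(C(OC)OC)c(Oc4cc(C(OC)OC)c(Oc5cc(C(OC)OC)c(Oc6cc(OC)c(OC)c(OC)c6)c(C(OC)OC)c5)c(C(OC)OC)c4)c(C(OC)OC)c3)c(C(OC)OC)c2)c(C=O)c1
F6 | step 2 | 3,5‑bis(bromomethyl)‑4‑fluorophenyl acetate | CC(=O)Oc1cc(CBr)c(F)c(CBr)c1
F7 | step 2 | (5‑acetoxy‑2‑fluoro‑1,3‑phenylene)bis(methylene) diacetate | CC(=O)OCc1cc(OC(C)=O)cc(COC(C)=O)c1F
F8 | step 2 | 4‑fluoro‑3,5‑bis(hydroxymethyl)phenol | OCc1cc(O)cc(CO)c1F
F9 | step 16 | tetradeca-acetate of the target | CC(=O)Oc1cc(OC(C)=O)c(Oc2cc(OC(C)=O)c(Oc3cc(OC(C)=O)c(Oc4cc(OC(C)=O)c(Oc5cc(OC(C)=O)c(Oc6cc(OC(C)=O)c(OC(C)=O)c(OC(C)=O)c6)c(OC(C)=O)c5)c(OC(C)=O)c4)c(OC(C)=O)c3)c(OC(C)=O)c2)c(OC(C)=O)c1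
A1 | alternative 1 | 2,6‑dimethoxyphenol (syringol) | COc1cccc(OC)c1O
A2 | alternative 1 | syringol hexamer with free head phenol and para C–H on the tail ring | COc1cccc(OC)c1Oc1cc(OC)c(Oc2cc(OC)c(Oc3cc(OC)c(Oc4cc(OC)c(Oc5cc(OC)c(O)c(OC)c5)c(OC)c4)c(OC)c3)c(OC)c2)c(OC)c1
A3 | alternative 2 | dimethyl 3‑[2,6‑dimethoxy‑4‑(2,4,6‑trimethoxyphenoxy)phenoxy]glutaconate (double-bond geometry not defined) | COC(=O)C=C(CC(=O)OC)Oc1c(OC)cc(Oc2c(OC)cc(OC)cc2OC)cc1OC
A4 | alternative 2 | dimethyl 2‑{3,5‑dimethoxy‑4‑[3,5‑dimethoxy‑4‑(3,4,5‑trimethoxyphenoxy)phenoxy]phenoxy}malonate | COC(=O)C(Oc1cc(OC)c(Oc2cc(OC)c(Oc3cc(OC)c(OC)c(OC)c3)c(OC)c2)c(OC)c1)C(=O)OC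
A5 | alternative 2 | hexamer with ring C as dimethyl 4,6‑dihydroxyisophthalate | COc1cc(OC)c(Oc2cc(OC)c(Oc3c(C(=O)OC)c(O)c(Oc4cc(OC)c(Oc5cc(OC)c(Oc6cc(OC)c(OC)c(OC)c6)c(OC)c5)c(OC)c4)c(O)c3C(=O)OC)c(OC)c2)c(OC)c1
A6 | alternative 3 | CpRu+ complex of 2,5‑dichloro‑1,3‑dimethoxybenzene, hexafluorophosphate | COc1cc(Cl)cc(OC)c1Cl.c1cc[cH-]c1.[Ru+2].F[P-](F)(F)(F)(F)F
A7 | alternative 3 | 2,6‑dimethoxy‑4‑[2,6‑dimethoxy‑4‑(2,4,6‑trimethoxyphenoxy)phenoxy]phenol (ABC phenol) | Oc1c(OC)cc(Oc2c(OC)cc(Oc3c(OC)cc(OC)cc3OC)cc2OC)cc1OC
A8 | alternative 3 | 3,5‑dimethoxy‑4‑(3,4,5‑trimethoxyphenoxy)phenol (EF phenol) | Oc1cc(OC)c(Oc2cc(OC)c(OC)c(OC)c2)c(OC)c1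
A9 | alternative 3 | CpRu+ complex (on ring D) of the permethylated hexamer, hexafluorophosphate | COc1cc(OC)c(Oc2cc(OC)c(Oc3cc(OC)c(Oc4cc(OC)c(Oc5cc(OC)c(Oc6cc(OC)c(OC)c(OC)c6)c(OC)c5)c(OC)c4)c(OC)c3)c(OC)c2)c(OC)c1.c1cc[cH-]c1.[Ru+2].F[P-](F)(F)(F)(F)F
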